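**Plan**
- Cuts: the C6–prenyl bond (traced back to a 5‑O‑(1,1‑dimethylallyl) ether and a Claisen shift), C4–C4a (aryl anion plus amide), O1–C2 (phenol plus benzylic carbinol), C2–C3 (aldol) and C2'–geranyl (arylcopper plus allylic bromide).
- Forward order: the B‑ring aldehyde is geranylated and extended to a 3‑aryl‑3‑hydroxypropanoic Weinreb amide, which is joined through oxygen to 2‑bromo‑3,5‑dimethoxyphenol. The pyranone ring C, the only ring formed, is then closed, and O5 is finally unmasked and used to deliver the prenyl group to C6.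
- Enabling feature: the C4 carbonyl sits on C4a, the ring‑A carbon between C8a–O1 and C5–O. A bromine on that carbon marks the acylation site, and O1–C2–C3 is the three‑atom tether that makes the C4–C4a closure six‑membered with C2 already configured.
- Stereochemistry: C2 comes from a Ru‑catalysed asymmetric transfer hydrogenation giving the (R)‑carbinol, inverted to (S) in the Mitsunobu etherification. The geranyl E‑olefin is taken from geranyl bromide.

Key step: step 11

Remark: "geranyl" means (2E)‑3,7‑dimethylocta‑2,6‑dien‑1‑yl and TIPS means triisopropylsilyl; the five building blocks marked as starting materials in the compound list are assumed purchasable.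

**Route**

Step 1
Reactants: 1 2-bromo-3-hydroxy-4-methoxybenzaldehyde
Product: 2 2-(2-bromo-3-hydroxy-4-methoxyphenyl)-1,3-dioxolane
Conditions: HOCH2CH2OH, p-TsOH (cat.), toluene, reflux, Dean–Stark
Reagents that add atoms: ethylene glycol OCCO
Why: Acid-catalysed acetalisation with azeotropic removal of water masks the aldehyde against the organometallic chemistry of step 3, and the free phenol does not interfere.

Step 2
Reactants: 2 2-(2-bromo-3-hydroxy-4-methoxyphenyl)-1,3-dioxolane
Product: 3 2-[2-bromo-4-methoxy-3-(methoxymethoxy)phenyl]-1,3-dioxolane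
Conditions: MOMCl, i-Pr2NEt, CH2Cl2, 0 °C → rt
Reagents that add atoms: chloromethyl methyl ether COCCl
Why: Williamson-type O-alkylation of the phenol under amine base leaves the dioxolane intact and gives an ether that tolerates the aryllithium of the next step.

Step 3
Reactants: 3 2-[2-bromo-4-methoxy-3-(methoxymethoxy)phenyl]-1,3-dioxolane; 4 geranyl bromide
Product: 7 2-[2-geranyl-4-methoxy-3-(methoxymethoxy)phenyl]-1,3-dioxolane, via aryllithium 5 (not isolated), via arylcopper 6 (not isolated)
Conditions: n-BuLi, THF, −78 °C; CuBr·SMe2, −78 → −40 °C; then 4, −78 → 0 °C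
Reagents that add atoms: none
Why: Bromine–lithium exchange, transmetalation to copper and SN2-type allylic substitution at the primary carbon of geranyl bromide should join C2' to the geranyl CH2 with the E-olefin retained, γ-attack being disfavoured because it would build a quaternary benzylic carbon.

Step 4
Reactants: 7 2-[2-geranyl-4-methoxy-3-(methoxymethoxy)phenyl]-1,3-dioxolane
Product: 8 2-geranyl-3-hydroxy-4-methoxybenzaldehyde
Conditions: 2 M aq. HCl, THF–MeOH, 40 °C
Reagents that add atoms: water O
Why: Acid hydrolysis cleaves both acetals (dioxolane and aryl MOM ether) in one operation, under conditions kept mild so that the ortho-geranyl phenol does not cyclise to a chroman.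

Step 5
Reactants: 8 2-geranyl-3-hydroxy-4-methoxybenzaldehyde
Product: 9 2-geranyl-4-methoxy-3-(triisopropylsilyloxy)benzaldehyde
Conditions: TIPSCl, imidazole, DMAP (cat.), DMF, rt → 40 °C
Reagents that add atoms: chlorotriisopropylsilane CC(C)[Si](Cl)(C(C)C)C(C)C
Why: Silylation of the phenol installs a group that should withstand enolates, t-BuLi, MgI2 and DBU and leave at the end with fluoride; it is introduced only now because an ortho-lithiated aryl silyl ether in step 3 would suffer retro-Brook silyl migration.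

Step 6
Reactants: 9 2-geranyl-4-methoxy-3-(triisopropylsilyloxy)benzaldehyde; 10 N-methoxy-N-methylacetamide
Product: 12 rac-3-hydroxy-N-methoxy-N-methyl-3-[2-geranyl-4-methoxy-3-(triisopropylsilyloxy)phenyl]propanamide, via lithium enolate 11 (not isolated)
Conditions: LDA, THF, −78 °C; then 9; aq. NH4Cl
Reagents that add atoms: none
Why: Aldol addition of the amide lithium enolate to the non-enolisable aldehyde forms the C2–C3 bond without a Lewis acid that could provoke a Prins-type reaction of the neighbouring geranyl olefin; the carbinol is racemic here because its configuration is set in step 8.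

Step 7
Reactants: 12 rac-3-hydroxy-N-methoxy-N-methyl-3-[2-geranyl-4-methoxy-3-(triisopropylsilyloxy)phenyl]propanamide
Product: 13 N-methoxy-N-methyl-3-oxo-3-[2-geranyl-4-methoxy-3-(triisopropylsilyloxy)phenyl]propanamide
Conditions: Dess–Martin periodinane, CH2Cl2, 0 °C → rt
Reagents that add atoms: none
Why: Dess–Martin oxidation converts the benzylic secondary alcohol into the β-keto amide under nearly neutral conditions that spare the trisubstituted olefins and the silyl ether.

Step 8
Reactants: 13 N-methoxy-N-methyl-3-oxo-3-[2-geranyl-4-methoxy-3-(triisopropylsilyloxy)phenyl]propanamide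
Product: 14 (3R)-3-hydroxy-N-methoxy-N-methyl-3-[2-geranyl-4-methoxy-3-(triisopropylsilyloxy)phenyl]propanamide
Conditions: RuCl[(R,R)-TsDPEN](p-cymene) (2 mol%), HCO2H–Et3N (5:2), CH2Cl2, 30 °C
Reagents that add atoms: none
Why: Noyori–Ikariya asymmetric transfer hydrogenation of the aryl ketone, in which the (R,R)-ligand delivers hydride through the CH/π-organised outer-sphere transition state to the face giving the (R)-carbinol, while isolated olefins and the amide N–O bond are not reduced.

Step 9
Reactants: 15 3,5-dimethoxyphenol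
Product: 16 2-bromo-3,5-dimethoxyphenol
Conditions: NBS (1.0 equiv), i-Pr2NH (10 mol%), CH2Cl2, −78 → 0 °C
Reagents that add atoms: N-bromosuccinimide O=C1CCC(=O)N1Br
Why: Electrophilic aromatic bromination, steered ortho to the hydroxyl by the hydrogen-bonded N-bromoamine, places bromine on the carbon that becomes C4a; the isomer brominated para to the hydroxyl would be removed by chromatography.

Step 10
Reactants: 14 (3R)-3-hydroxy-N-methoxy-N-methyl-3-[2-geranyl-4-methoxy-3-(triisopropylsilyloxy)phenyl]propanamide; 16 2-bromo-3,5-dimethoxyphenol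
Product: 17 (3S)-3-(2-bromo-3,5-dimethoxyphenoxy)-N-methoxy-N-methyl-3-[2-geranyl-4-methoxy-3-(triisopropylsilyloxy)phenyl]propanamide
Conditions: PPh3, DIAD, toluene, 0 °C → rt
Reagents that add atoms: none
Why: Mitsunobu etherification, in which the bromophenol displaces the alkoxyphosphonium group in an SN2 step, forms O1–C2 with inversion so that the (R)-carbinol becomes the (S)-aryl ether; the non-polar solvent and low temperature are chosen to suppress ionisation at the benzylic carbon.

Step 11
Reactants: 17 (3S)-3-(2-bromo-3,5-dimethoxyphenoxy)-N-methoxy-N-methyl-3-[2-geranyl-4-methoxy-3-(triisopropylsilyloxy)phenyl]propanamide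
Product: 20 (2S)-5,7-dimethoxy-2-[2-geranyl-4-methoxy-3-(triisopropylsilyloxy)phenyl]chroman-4-one, via aryllithium 18 (not isolated), via tetrahedral lithium adduct 19 (not isolated)
Conditions: t-BuLi (2.1 equiv), THF, −100 → −78 °C; then sat. aq. NH4Cl
Reagents that add atoms: none
Why: t-BuLi exchanges the bromine at the future C4a for lithium (the second equivalent destroys t-BuBr), and aryllithium 18, held between the O1 ether oxygen and the 5-methoxy group, adds to the tethered N-methoxy-N-methylamide carbonyl to form the C4–C4a bond. This is a Parham cyclisation, the anionic ring-closing acylation known for β-aryloxy Weinreb amides leading to chroman-4-ones. Ring C (the pyranone) closes in a 6-exo-trig mode, and the Li–O–N chelate of adduct 19 keeps the carbonyl masked until the aqueous quench, so neither over-addition nor a ketone enolate can arise. No stereocentre remains from the step (the C4 centre of 19 is lost on collapse), and C2 keeps the (S) configuration of step 10 because C3 is never deprotonated and the aryloxide therefore cannot be expelled and re-added. The selectivity needed is exchange over α-deprotonation of the amide and over direct attack of t-BuLi on it, which the fast exchange of a doubly oxygen-flanked aryl bromide at −100 °C should secure, while the bromine position alone fixes acylation at C4a and not at C8.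

Step 12
Reactants: 20 (2S)-5,7-dimethoxy-2-[2-geranyl-4-methoxy-3-(triisopropylsilyloxy)phenyl]chroman-4-one
Product: 21 (2S)-5-hydroxy-7-methoxy-2-[2-geranyl-4-methoxy-3-(triisopropylsilyloxy)phenyl]chroman-4-one
Conditions: MgI2·OEt2 (3 equiv), toluene–Et2O, 60 °C; then aq. NH4Cl
Reagents that add atoms: none
Why: Chelation-controlled ether cleavage, in which magnesium bridges the C4 carbonyl and the 5-methoxy oxygen so that iodide removes only that methyl group by SN2 attack, should leave the 7- and 4'-methyl ethers, the silyl ether and the olefins untouched.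

Step 13
Reactants: 21 (2S)-5-hydroxy-7-methoxy-2-[2-geranyl-4-methoxy-3-(triisopropylsilyloxy)phenyl]chroman-4-one; 22 3-chloro-3-methylbut-1-yne
Product: 23 (2S)-7-methoxy-5-[(2-methylbut-3-yn-2-yl)oxy]-2-[2-geranyl-4-methoxy-3-(triisopropylsilyloxy)phenyl]chroman-4-one
Conditions: CuCl2·2H2O (1 mol%), DBU, MeCN, 0 °C → rt
Reagents that add atoms: none
Why: Copper-catalysed propargylic substitution through a copper acetylide/allenylidene is the standard way to place a tertiary 1,1-dimethylpropargyl group on a phenol oxygen, and with the 3'-oxygen silylated only O5 can react.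

Step 14
Reactants: 23 (2S)-7-methoxy-5-[(2-methylbut-3-yn-2-yl)oxy]-2-[2-geranyl-4-methoxy-3-(triisopropylsilyloxy)phenyl]chroman-4-one
Product: 24 (2S)-7-methoxy-5-[(2-methylbut-3-en-2-yl)oxy]-2-[2-geranyl-4-methoxy-3-(triisopropylsilyloxy)phenyl]chroman-4-one
Conditions: H2 (1 atm), Lindlar catalyst, quinoline, EtOAc, rt
Reagents that add atoms: none
Why: Lindlar semihydrogenation reduces the terminal alkyne to the vinyl group much faster than it touches trisubstituted olefins or the aryl ketone.

Step 15
Reactants: 24 (2S)-7-methoxy-5-[(2-methylbut-3-en-2-yl)oxy]-2-[2-geranyl-4-methoxy-3-(triisopropylsilyloxy)phenyl]chroman-4-one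
Product: 26 (2S)-5-hydroxy-7-methoxy-6-(3-methylbut-2-en-1-yl)-2-[2-geranyl-4-methoxy-3-(triisopropylsilyloxy)phenyl]chroman-4-one, via cyclohexadienone 25 (not isolated)
Conditions: toluene, 110 °C, sealed tube
Reagents that add atoms: none
Why: The aromatic Claisen rearrangement ([3,3]-sigmatropic shift) moves the allyl unit with allylic transposition from O5 to C6, the only ortho carbon that carries hydrogen (C4a is quaternary), so the tertiary ether becomes the linear 3-methylbut-2-enyl group and tautomerisation of dienone 25 restores the hydrogen-bonded 5-phenol.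

Step 16
Reactants: 26 (2S)-5-hydroxy-7-methoxy-6-(3-methylbut-2-en-1-yl)-2-[2-geranyl-4-methoxy-3-(triisopropylsilyloxy)phenyl]chroman-4-one
Product: 27 (2S)-2-(2-geranyl-3-hydroxy-4-methoxyphenyl)-5-hydroxy-7-methoxy-6-(3-methylbut-2-en-1-yl)chroman-4-one
Conditions: TBAF, AcOH, THF, 0 °C
Reagents that add atoms: none
Why: Fluoride-induced desilylation of the aryl silyl ether, buffered with acetic acid so that no phenoxide or enolate opens the pyranone ring, frees the 3'-hydroxyl without acid that could cyclise the prenyl or geranyl chains onto the neighbouring phenols.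

**Compound list**

1 | 2-bromo-3-hydroxy-4-methoxybenzaldehyde | COc1ccc(C=O)c(Br)c1O | starting material
2 | 2-(2-bromo-3-hydroxy-4-methoxyphenyl)-1,3-dioxolane | COc1ccc(C2OCCO2)c(Br)c1O | intermediate
3 | 2-[2-bromo-4-methoxy-3-(methoxymethoxy)phenyl]-1,3-dioxolane | COCOc1c(OC)ccc(C2OCCO2)c1Br | intermediate
4 | geranyl bromide, (2E)-1-bromo-3,7-dimethylocta-2,6-diene | CC(C)=CCC/C(C)=C/CBr | starting material
5 | [2-(1,3-dioxolan-2-yl)-5-methoxy-6-(methoxymethoxy)phenyl]lithium | COCOc1c(OC)ccc(C2OCCO2)c1[Li] | intermediate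
6 | [2-(1,3-dioxolan-2-yl)-5-methoxy-6-(methoxymethoxy)phenyl]copper(I) | COCOc1c(OC)ccc(C2OCCO2)c1[Cu] | intermediate
7 | 2-[2-geranyl-4-methoxy-3-(methoxymethoxy)phenyl]-1,3-dioxolane | COCOc1c(OC)ccc(C2OCCO2)c1C/C=C(\C)CCC=C(C)C | intermediate
8 | 2-geranyl-3-hydroxy-4-methoxybenzaldehyde | COc1ccc(C=O)c(C/C=C(\C)CCC=C(C)C)c1O | intermediate
9 | 2-geranyl-4-methoxy-3-(triisopropylsilyloxy)benzaldehyde | COc1ccc(C=O)c(C/C=C(\C)CCC=C(C)C)c1O[Si](C(C)C)(C(C)C)C(C)C | intermediate
10 | N-methoxy-N-methylacetamide | CC(=O)N(C)OC | starting material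
11 | lithium 1-[methoxy(methyl)amino]ethen-1-olate (enolate of 10) | C=C(O[Li])N(C)OC | intermediate
12 | rac-3-hydroxy-N-methoxy-N-methyl-3-[2-geranyl-4-methoxy-3-(triisopropylsilyloxy)phenyl]propanamide | COc1ccc(C(O)CC(=O)N(C)OC)c(C/C=C(\C)CCC=C(C)C)c1O[Si](C(C)C)(C(C)C)C(C)C | intermediate
13 | N-methoxy-N-methyl-3-oxo-3-[2-geranyl-4-methoxy-3-(triisopropylsilyloxy)phenyl]propanamide | COc1ccc(C(=O)CC(=O)N(C)OC)c(C/C=C(\C)CCC=C(C)C)c1O[Si](C(C)C)(C(C)C)C(C)C | intermediate
14 | (3R)-3-hydroxy-N-methoxy-N-methyl-3-[2-geranyl-4-methoxy-3-(triisopropylsilyloxy)phenyl]propanamide | COc1ccc([C@H](O)CC(=O)N(C)OC)c(C/C=C(\C)CCC=C(C)C)c1O[Si](C(C)C)(C(C)C)C(C)C | intermediate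
15 | 3,5-dimethoxyphenol | COc1cc(O)cc(OC)c1 | starting material
16 | 2-bromo-3,5-dimethoxyphenol | COc1cc(O)c(Br)c(OC)c1 | intermediate
17 | (3S)-3-(2-bromo-3,5-dimethoxyphenoxy)-N-methoxy-N-methyl-3-[2-geranyl-4-methoxy-3-(triisopropylsilyloxy)phenyl]propanamide | COc1ccc([C@@H](Oc2cc(OC)cc(OC)c2Br)CC(=O)N(C)OC)c(C/C=C(\C)CCC=C(C)C)c1O[Si](C(C)C)(C(C)C)C(C)C | intermediate
18 | aryllithium from 17 (lithium in place of bromine at the future C4a) | COc1ccc([C@@H](Oc2cc(OC)cc(OC)c2[Li])CC(=O)N(C)OC)c(C/C=C(\C)CCC=C(C)C)c1O[Si](C(C)C)(C(C)C)C(C)C | intermediate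
19 | lithium (2S)-5,7-dimethoxy-4-[methoxy(methyl)amino]-2-[2-geranyl-4-methoxy-3-(triisopropylsilyloxy)phenyl]chroman-4-olate (C4 unassigned) | COc1ccc([C@@H]2CC(O[Li])(N(C)OC)c3c(cc(OC)cc3OC)O2)c(C/C=C(\C)CCC=C(C)C)c1O[Si](C(C)C)(C(C)C)C(C)C | intermediate
20 | (2S)-5,7-dimethoxy-2-[2-geranyl-4-methoxy-3-(triisopropylsilyloxy)phenyl]chroman-4-one | COc1ccc([C@@H]2CC(=O)c3c(cc(OC)cc3OC)O2)c(C/C=C(\C)CCC=C(C)C)c1O[Si](C(C)C)(C(C)C)C(C)C | intermediate
21 | (2S)-5-hydroxy-7-methoxy-2-[2-geranyl-4-methoxy-3-(triisopropylsilyloxy)phenyl]chroman-4-one | COc1ccc([C@@H]2CC(=O)c3c(cc(OC)cc3O)O2)c(C/C=C(\C)CCC=C(C)C)c1O[Si](C(C)C)(C(C)C)C(C)C | intermediate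
22 | 3-chloro-3-methylbut-1-yne | C#CC(C)(C)Cl | starting material
23 | (2S)-7-methoxy-5-[(2-methylbut-3-yn-2-yl)oxy]-2-[2-geranyl-4-methoxy-3-(triisopropylsilyloxy)phenyl]chroman-4-one | COc1ccc([C@@H]2CC(=O)c3c(cc(OC)cc3OC(C)(C)C#C)O2)c(C/C=C(\C)CCC=C(C)C)c1O[Si](C(C)C)(C(C)C)C(C)C | intermediate
24 | (2S)-7-methoxy-5-[(2-methylbut-3-en-2-yl)oxy]-2-[2-geranyl-4-methoxy-3-(triisopropylsilyloxy)phenyl]chroman-4-one | COc1ccc([C@@H]2CC(=O)c3c(cc(OC)cc3OC(C)(C)C=C)O2)c(C/C=C(\C)CCC=C(C)C)c1O[Si](C(C)C)(C(C)C)C(C)C | intermediate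
25 | (2S)-7-methoxy-6-(3-methylbut-2-en-1-yl)-2-[2-geranyl-4-methoxy-3-(triisopropylsilyloxy)phenyl]-2,3-dihydro-4H-chromene-4,5(6H)-dione (C6 unassigned) | COc1ccc([C@@H]2CC(=O)C3=C(C=C(OC)C(CC=C(C)C)C3=O)O2)c(C/C=C(\C)CCC=C(C)C)c1O[Si](C(C)C)(C(C)C)C(C)C | intermediate
26 | (2S)-5-hydroxy-7-methoxy-6-(3-methylbut-2-en-1-yl)-2-[2-geranyl-4-methoxy-3-(triisopropylsilyloxy)phenyl]chroman-4-one | COc1ccc([C@@H]2CC(=O)c3c(cc(OC)c(CC=C(C)C)c3O)O2)c(C/C=C(\C)CCC=C(C)C)c1O[Si](C(C)C)(C(C)C)C(C)C | intermediate
27 | (2S)-2-(2-geranyl-3-hydroxy-4-methoxyphenyl)-5-hydroxy-7-methoxy-6-(3-methylbut-2-en-1-yl)chroman-4-one | COc1ccc([C@@H]2CC(=O)c3c(cc(OC)c(CC=C(C)C)c3O)O2)c(C/C=C(\C)CCC=C(C)C)c1O | target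

**Step count**
Total: 16 steps. Longest linear sequence: 15 steps (steps 1–8 and 10–16, from compound 1); step 9 is a one-step side branch.

**Steps most likely to fail**

Step 10 (Mitsunobu etherification). The alkoxyphosphonium intermediate sits on a benzylic carbon para to a methoxy group, so partial ionisation could erode the enantiomeric purity. The betaine could also dehydrate the β-hydroxy amide to the cinnamamide. The fallback gives up stereospecific substitution and takes the configuration from a kinetic resolution instead. It sets out from racemic alcohol 12, so steps 7 and 8 are skipped. Mitsunobu coupling of 12 with 16 should give the racemic aryl ether F1. Bromine–lithium exchange and cyclisation as in step 11 should give the racemic flavanone F2. Asymmetric transfer hydrogenation with RuCl[(R,R)-TsDPEN](p-cymene) and HCO2H–Et3N should then consume the (2R)-enantiomer, matched for cis-selective hydride delivery, as the (2R,4R)-flavan-4-ol F3. The unreacted (2S)-ketone is separated by chromatography, and the route is rejoined at 20.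

Step 11 (ring-closing acylation). Proton transfer from C3 to t-BuLi or to the aryllithium would expel the aryloxide by β-elimination, and t-BuLi could add directly to the amide. The fallback keeps the C4–C4a closure but generates a less basic aryl nucleophile by iodine–magnesium exchange. It sets out from 15, which is ortho-iodinated (NIS, CH2Cl2, −78 °C) to 2-iodo-3,5-dimethoxyphenol F4. Mitsunobu coupling of F4 with 14 should give the (S)-iodo ether F5. Treatment with i-PrMgCl·LiCl in THF at −40 °C should give the arylmagnesium chloride F6, which on warming to 0 °C adds to the Weinreb amide. The route is rejoined at 20.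

Step 13 (O-propargylation of the 5-hydroxyl). The hydrogen-bonded 5-phenoxide is a poor nucleophile, and prolonged exposure to DBU could open the pyranone ring by retro-oxa-Michael reaction and scramble C2. The fallback replaces copper/base chemistry by a neutral palladium-catalysed decarboxylative allylation. It sets out from 21, which is treated with tert-butyl 2-methylbut-3-en-2-yl carbonate and Pd(PPh3)4 (cat.) in THF at 0 °C. Under kinetic control the π-prenyl palladium complex should be attacked at its tertiary terminus and give the 1,1-dimethylallyl ether directly. The route is rejoined at 24, and step 14 is no longer needed.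

**Further compounds**
F1 | step 10 | rac-3-(2-bromo-3,5-dimethoxyphenoxy)-N-methoxy-N-methyl-3-[2-geranyl-4-methoxy-3-(triisopropylsilyloxy)phenyl]propanamide | COc1ccc(C(Oc2cc(OC)cc(OC)c2Br)CC(=O)N(C)OC)c(C/C=C(\C)CCC=C(C)C)c1O[Si](C(C)C)(C(C)C)C(C)C
F2 | step 10 | rac-5,7-dimethoxy-2-[2-geranyl-4-methoxy-3-(triisopropylsilyloxy)phenyl]chroman-4-one | COc1ccc(C2CC(=O)c3c(cc(OC)cc3OC)O2)c(C/C=C(\C)CCC=C(C)C)c1O[Si](C(C)C)(C(C)C)C(C)C
F3 | step 10 | (2R,4R)-5,7-dimethoxy-2-[2-geranyl-4-methoxy-3-(triisopropylsilyloxy)phenyl]chroman-4-ol | COc1ccc([C@H]2C[C@@H](O)c3c(cc(OC)cc3OC)O2)c(C/C=C(\C)CCC=C(C)C)c1O[Si](C(C)C)(C(C)C)C(C)C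
F4 | step 11 | 2-iodo-3,5-dimethoxyphenol | COc1cc(O)c(I)c(OC)c1
F5 | step 11 | (3S)-3-(2-iodo-3,5-dimethoxyphenoxy)-N-methoxy-N-methyl-3-[2-geranyl-4-methoxy-3-(triisopropylsilyloxy)phenyl]propanamide | COc1ccc([C@@H](Oc2cc(OC)cc(OC)c2I)CC(=O)N(C)OC)c(C/C=C(\C)CCC=C(C)C)c1O[Si](C(C)C)(C(C)C)C(C)C
F6 | step 11 | arylmagnesium chloride from F5 (MgCl in place of iodine) | COc1ccc([C@@H](Oc2cc(OC)cc(OC)c2[Mg]Cl)CC(=O)N(C)OC)c(C/C=C(\C)CCC=C(C)C)c1O[Si](C(C)C)(C(C)C)C(C)C
F0 | step 13 | none | none
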